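Our closed, stirred vessel has held two charges at one temperature, and before the east flask goes in we must decide how much partner to give it and which earlier run may stand in for it.

| setting | south-west | north-east | east |
|---|---|---|---|
| starting material | 0.0500 M | 0.0500 M | 0.0170 M |
| partner | 0.0600 M | 0.0900 M | 0.0600 M |
| free catalyst | 2.50 × 10⁻⁴ M | 2.50 × 10⁻⁴ M | 2.50 × 10⁻⁴ M |
| time |  |  | 81 min |

| run | time / min | [starting material] / M |
|---|---|---|
| south-west run | 4.6 | 0.04472 |
| south-west run | 14 | 0.03486 |
| south-west run | 27 | 0.02432 |
| south-west run | 42 | 0.01617 |
| south-west run | 61 | 0.01033 |
| south-west run | 81 | 0.00714 |
| north-east run | 4.6 | 0.04550 |
| north-east run | 14 | 0.03745 |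
| north-east run | 27 | 0.02892 |
| north-east run | 42 | 0.02115 |
| north-east run | 61 | 0.01456 |
| north-east run | 81 | 0.01036 |

(standard deviation of a reading: 2 × 10⁻⁴ M)

- the power of [partner] that the first rate follows, about the charge of the south-west run; measure it at two percent of starting material made into product
- starting material in the east run at 81 min, as a share of the starting material charged

- Overall: starting material + partner -> product, with free catalyst as catalyst.
- Constant volume, constant temperature.
- Readings of a species count what is bound in complexes too.
- "The second partner" is partner.
- An order is taken over about fifteen percent of the charge, up and down.

Over the first 14 min of the south-west run, the natural logarithm of [starting material] falls by 0.0258 /min. We call this k, the pseudo-first-order constant: the fall of that logarithm per minute over a stretch of a run. The north-east run gives 0.0206 /min over the same stretch, so its richer charge is slower, and we stay with 0.0600 M of partner.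

Starting material is the limiting reagent of the east flask, so its partner can fall from 0.0600 M to 0.0430 M and no lower. In the south-west run, the stretch we read took partner from 0.0600 M to 0.0449 M, which is nearly the same window. We therefore carry k over to the east flask, as a reading with a scatter of about 4.10 × 10⁻⁴ /min.

Our own reckoning then leaves 12.4% of the starting material charged to the east flask at 81 min. The two values of k also give a power of partner of −0.546, though that is a chord from 0.0600 M to 0.0900 M of partner, read over the first 14 min, and the order asked for is taken about the south-west charge at two percent turned.

The forecast says −0.45 and 13%, on the ground: “More partner therefore slows the reaction”. Its share is higher than ours, and its power is less negative than ours. We charge the east flask as planned.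

The east run keeps 13.5% of its starting material at 81 min, and the power of partner about the south-west charge comes to −0.58. The steps behind the flask are these:

    free catalyst + starting material ⇌ catalyst-substrate complex (519.6 /M/min, 57.66 /min)
    catalyst-substrate complex + partner → product + free catalyst (4668 /M/min)
    free catalyst + partner ⇌ idle catalyst-reagent complex, settled at all times (57.50 /M)
    free catalyst + product → spent catalyst + product (1.026 /M/min)

Where two percent of the south-west charge of starting material has turned, the rate of product formation in the north-east run is 0.77 of that in the south-west run. Read as k over its whole 81 min, the east result is 0.0248 /min, lower than the value carried from the first 14 min of the south-west run. In the north-east run, a quarter of the charge has become product at 14.9 min, which gives k = 0.0193 /min, and the same mark in the south-west run, at 11.4 min, gives 0.0252 /min.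

(The earlier runs and the new flask are simulated with made-up constants, noise included.)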